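## The problem

The target 34 is a trans-fused hydroazulene of the daucane type. Its fifteen skeletal carbons are numbered here C1(CH3)=C2–C3–C4(CH3)–C5(H)–C6(O-aroyl)–C7 around the seven-membered ring and C4–C5–C8(OH)(i-Pr)–C9–C10(OH) around the cyclopentane; β denotes the face of the angular C4 methyl group. Five stereocentres are packed onto C4 (quaternary), C5 (α-H), C6 (α-acyloxy), C8 (β-OH, α-isopropyl) and C10 (α-OH). C4 and C10 can be fixed together, and in absolute terms, by desymmetrising a 2,2-disubstituted cyclopentane-1,3-dione. On the resulting ring the α-oxygen at C10 and the α-chain at C4 leave the β face open, which is the face from which the C5 substituent and the C8 oxygen must both arrive, so C4/C10 can control C5 and C5 can then control C8. C6 lies outside the cyclopentane and is poorly served by reduction of a C6 ketone, because such a ketone makes C5 epimerisable and the trans-fused hydroazulenone is not the safe thermodynamic isomer. The groups that limit the reagents are the aryl ester with its free phenol (organolithiums, hydrides, strong base), the tertiary C8 alcohol 1,3 to the C6 oxygen (dehydration, silyl or acyl migration), and the trisubstituted C1=C2 alkene (acid, hydrogenation). The enabling feature is the segment C6(OH)–C7H2–C1(CH3)=C2H, a homoallylic alcohol whose cis alkene is held in the ring: it is the retron of a [2,3]-Wittig shift, and reconnecting the C6 oxygen to C2 gives a tetrahydropyran (O, C2, C3, C4, C5, C6) with an isopropenyl group on C2 and a carbanion equivalent on C6.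

## Retrosynthesis

**Ester last.** The C6–O acyl bond and the two silyl ethers of 33 are cut first, giving diol 28 and acid 31 (from 29). The aryl ester would not survive the organolithium chemistry that builds the ring, and acylation of a secondary alcohol beside a hindered tertiary one needs no protecting group on C8.

**Ring expansion.** In 28 the C6–C7 bond is cut and the C6 oxygen is rejoined to C2, which leads to hydroxy stannane 27. Against a ring-closing metathesis across C1=C2 or a carbonyl addition at C6–C7, this cut makes the C6–C7 bond, the cis alkene and the C6 carbinol in one event and transfers configuration from two ring centres to C6. The precursor is a six-membered cyclic ether, which lactone chemistry can deliver. The forward step needs a C6 carbanion of defined configuration and an axial isopropenyl group. The C8 hydroxyl is left free in 27, because a silyl ether there would sit 1,4 to the carbanion and could migrate to carbon.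

**Tin at the anomeric carbon.** The C6–Sn bond of 27 is traced to anomeric chloride 26, lactol 22 and lactone 23. The lactone comes from triol 20 by oxidation of the primary C6 alcohol, which forms the ring O–C6 bond; this leaves C2 as a plain secondary allylic alcohol.

**The C2 carbinol.** Triol 20 is cut at C2–H and then at C1–C2, giving dihydroxy enone 19 and, behind it, lactone 16 plus 2-bromopropene 17. The isopropenyl group in 27 must be axial and syn to the angular methyl, the less stable arrangement, so substrate control cannot be relied on. A reagent-controlled ketone reduction on the open chain is preferred to a direct carbonyl addition of unknown facial bias.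

**The acetate arm.** The C2 carbonyl of 16 is the inner carbon of the allyl group of diol 14, released by oxidative cleavage; the primary C6 hydroxyl closes the lactone. The allyl group serves from the first step as a masked two-carbon arm that tolerates bases, reducing metals and Lewis acids.

**C5 and C8.** Diol 14 is cut at C9–H and C8–O (epoxide 13) and then at C5–C6 (homoallylic alcohol 12 from cyclopentene 11). Addition of an isopropyl nucleophile to a C8 ketone would come from the open β face and give the wrong carbinol, and hydrogenation or hydroboration would not spare the allyl group. An electrophilic one-carbon ene reaction instead uses the open β face to place C6 correctly, and the new hydroxymethyl group then directs the C8 oxygen to the same face.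

**The isopropyl group.** Cyclopentene 11 goes back through enol triflate 10 and isopropylidene ketone 8 to aldol 6 and ketone 5. The three isopropyl carbons enter by aldol condensation at the only enolisable position, and the reduction–triflation–reduction sequence moves the unsaturation from C5=O to C5=C8.

**The first stereocentres.** Ketone 5 is the silyl ether of ketol 4, which comes from the prochiral dione 3, made from 1 and 2. One enantiotopic-group-selective reduction sets C10 and, by breaking the symmetry, the quaternary C4.

## Roads not taken

Alternative 1: The five-membered ring is cut at C4–C10 and C5–C8, leaving the seven-membered ring as dienone A1. A chiral N-heterocyclic carbene–copper catalyst made from Cu(OTf)2 would transfer the 1-silylvinyl group of alane A2 to C4 of A1, and the aluminium enolate would be trapped at C5 by aldehyde A3 to give A4; no ring closes.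
- Merits: catalytic control of absolute configuration; the quaternary centre and the trans C4/C5 relationship in one operation; a seven-membered ring that already carries the C1=C2 alkene and the C6 oxygen.
- Weak points: A1 holds a β,γ-alkene that can slip into conjugation. The cyclopentane must still be closed at C8–C9, which requires oxidising the aldol carbinol (its stereocentre is discarded) and creating the tertiary C8 carbinol during ring closure. The C10 hydroxyl must be drawn from the vinylsilane, and the C6 ketone must be reduced to the α-alcohol beside an epimerisable C5.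
- Comparison: this road is ahead in step count to a bicyclic intermediate and in precedent for its key step. The chosen plan sets against it that C4 and C10 are fixed at the outset, C5 and C8 are set on a rigid five-membered ring before the large ring exists, and C6 is never a ketone.

Alternative 2: The seven-membered ring is cut at C1–C7 and C3–C4 into vinyldiazoacetate A5 and dienyl ether A6. With dirhodium tetrakis[(S)-N-(4-dodecylbenzenesulfonyl)prolinate] (divalent rhodium) the carbenoid of A5 would cyclopropanate the ethoxyvinyl group of A6, and Cope rearrangement of the cis-divinylcyclopropane would give A7, closing the seven-membered ring on the cyclopentenone.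
- Merits: convergent; ring and quaternary C4 in one catalytic enantioselective step of a well-studied class; a C8 ketone in place for the isopropyl group.
- Weak points: A7 has an ester where C1 needs a methyl group. It has no oxygen at C10, so an unactivated methylene would have to be hydroxylated late. The C5=C6 enol ether leads back to a C6 ketone with an epimerisable C5. The Cope step must build a quaternary centre at the β-carbon of an enone.
- Comparison: for a daucane without the C10 hydroxyl this road would be shorter and more convergent. For this target the missing C10 oxygen decides, and the chosen plan sets against its own length that the C10 oxygen is present from the first stereo-defining step.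

Alternative 3: The C4–C5 bond is cut and C4–C6 rejoined, turning the hydroazulene into cis-decalin hydroxy mesylate A10, derived from the cycloadduct of quinone A8 and diene A9. With KOtBu (or Et2AlCl) the C6 alkoxide pushes the antiperiplanar C4–C6 bond to C5 as the mesylate leaves. One six-membered ring contracts to the cyclopentane and the other expands to the cycloheptenone A11.
- Merits: all fifteen carbons from two cheap materials in one cycloaddition; a stereospecific 1,2-shift of a known type that sets the trans fusion by inversion at C5.
- Weak points: site and regiochemistry of the cycloaddition on A8, and the need for an enantioselective version. A10 needs its stereocentres and two differentiated oxygens installed one by one on a flexible cis-decalin. A11 is again a C6 ketone whose reduction must give the α-alcohol.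
- Comparison: skeletal economy and the known key step are better here. The chosen plan sets against this a secure absolute configuration, fewer late stereochemical decisions, and C6 delivered directly as the carbinol.

Key step: step 17

Remark on the chemistry: the minor diastereomer of the microbial reduction (step 2) and the minor C2 epimer of step 13 are assumed to be separable by chromatography, the latter at the stage of lactone 23.

## Steps

Step 1
Reactants: 1 2-methylcyclopentane-1,3-dione; 2 allyl bromide
Product: 3 2-allyl-2-methylcyclopentane-1,3-dione
Conditions: NaOH (1 M, aq), rt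
Reagents that add atoms: none
Why: C-alkylation of the stabilised dione enolate with a reactive allylic halide in water is a standard route to 2,2-disubstituted cyclopentane-1,3-diones; the product is achiral.

Step 2
Reactants: 3 2-allyl-2-methylcyclopentane-1,3-dione
Product: 4 (2S,3S)-2-allyl-3-hydroxy-2-methylcyclopentan-1-one (hydroxyl cis to allyl)
Conditions: baker's yeast (Saccharomyces cerevisiae), sucrose, H2O, 30 °C
Reagents that add atoms: none
Why: Enantiotopic-group-selective microbial reduction of a prochiral 2,2-disubstituted cyclopentane-1,3-dione, a known reaction of this substrate class; one carbonyl becomes the (S)-carbinol, which sets C10 (α-OH) and thereby the quaternary C4.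

Step 3
Reactants: 4 (2S,3S)-2-allyl-3-hydroxy-2-methylcyclopentan-1-one
Product: 5 (2S,3S)-2-allyl-3-(tert-butyldimethylsilyloxy)-2-methylcyclopentan-1-one
Conditions: TBSCl, imidazole, DMF, rt
Reagents that add atoms: tert-butyldimethylsilyl chloride, CC(C)(C)[Si](C)(C)Cl
Why: Standard silylation of a secondary alcohol; the TBS ether survives enolates, dissolving metal, Lewis acid and organolithiums and adds bulk to the α face.

Step 4
Reactants: 5 (2S,3S)-2-allyl-3-(tert-butyldimethylsilyloxy)-2-methylcyclopentan-1-one
Product: 6 aldol adduct, the 5-(2-hydroxypropan-2-yl) derivative of 5 (both C8 epimers)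
Conditions: LiN(i-Pr)2, THF, −78 °C; acetone; AcOH, −78 °C
Reagents that add atoms: acetone, CC(C)=O
Why: Only C8 carries α-hydrogens (C4 is quaternary), so a single lithium enolate forms and adds to acetone (aldol addition); the new C8 centre is removed in the next step.

Step 5
Reactants: 6 aldol adduct
Product: 8 (2S,3S)-2-allyl-3-(tert-butyldimethylsilyloxy)-2-methyl-5-(propan-2-ylidene)cyclopentan-1-one, via mesylate 7 (not isolated)
Conditions: MsCl, Et3N, CH2Cl2, 0 °C; then DBU, rt
Reagents that add atoms: methanesulfonyl chloride, CS(=O)(=O)Cl (retained only in intermediate 7)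
Why: Sulfonylation of the tertiary aldol and E1cB elimination complete an aldol condensation; DBU brings any β,γ-isomer into conjugation.

Step 6
Reactants: 8 isopropylidene ketone
Product: 10 enol triflate (C5–OTf, C5=C8, isopropyl on C8; C4 β-methyl/α-allyl, C10 α-OTBS), via lithium enolate 9 (not isolated)
Conditions: Li, t-BuOH (1 equiv), NH3(l)–THF, −78 °C; NH3 removed; PhNTf2, THF, −78 → 0 °C
Reagents that add atoms: N-phenylbis(trifluoromethanesulfonimide), O=S(=O)(N(c1ccccc1)S(=O)(=O)C(F)(F)F)C(F)(F)F; lithium, [Li] (in intermediate 9 only)
Why: Dissolving-metal reduction of an enone gives the tetrasubstituted enolate regiospecifically, and O-triflation traps it; the isolated terminal alkene and the silyl ether are inert to Li/NH3.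

Step 7
Reactants: 10 enol triflate
Product: 11 cyclopentene (C5H=C8 with isopropyl on C8; C4 β-methyl/α-allyl; C10 α-OTBS)
Conditions: Pd(OAc)2 (cat.), PPh3, HCO2H, Bu3N, DMF, 60 °C
Reagents that add atoms: none
Why: Palladium-catalysed formate reduction of an enol triflate (oxidative addition to zerovalent palladium, formate exchange, loss of CO2, C–H reductive elimination) places the trisubstituted alkene exactly at C5=C8.

Step 8
Reactants: 11 cyclopentene
Product: 12 homoallylic alcohol (C5 β-CH2OH, α-H; alkene moved to C8=C9)
Conditions: (CH2O)n, Me2AlCl, CH2Cl2, −78 → 0 °C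
Reagents that add atoms: paraformaldehyde (as formaldehyde), C=O
Why: Lewis acid promoted carbonyl-ene reaction: the formaldehyde–Me2AlCl complex bonds to the less substituted alkene carbon C5 while an allylic C9 hydrogen is transferred. Attack from the β face, away from the α-allyl and α-OTBS groups, sets C5; the monosubstituted allyl alkene is a far poorer ene partner.

Step 9
Reactants: 12 homoallylic alcohol
Product: 13 β-epoxide of 12 at C8–C9
Conditions: VO(acac)2 (cat.), t-BuOOH, CH2Cl2, 0 °C → rt
Reagents that add atoms: tert-butyl hydroperoxide, CC(C)(C)OO
Why: Hydroxyl-directed vanadium-catalysed epoxidation delivers oxygen syn to the β-CH2OH group, which is also the face anti to the allylic α-OTBS group; this sets the C8–O bond (β). The allyl alkene is remote from the hydroxyl and less nucleophilic.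

Step 10
Reactants: 13 epoxy alcohol
Product: 14 diol (C5 β-CH2OH; C8 β-OH, α-isopropyl; C4 β-methyl/α-allyl; C10 α-OTBS)
Conditions: LiEt3BH, THF, 0 → 50 °C
Reagents that add atoms: none
Why: SN2 hydride opening of a trisubstituted epoxide at its less substituted carbon (C9) leaves the C8–O bond untouched, so the tertiary carbinol keeps the configuration set in step 9.

Step 11
Reactants: 14 diol
Product: 16 trans-fused δ-lactone with carbonyl at C2 and ring oxygen on C6 (C8 hydroxyl free), via hydroxy methyl ester 15 (not isolated)
Conditions: O3, NaOH, MeOH–CH2Cl2, −78 °C; then PPTS (cat.), PhMe, 50 °C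
Reagents that add atoms: ozone, [O-][O+]=O; methanol, CO (retained only in intermediate 15)
Why: Ozonolysis in methanolic NaOH converts a terminal alkene directly into the methyl ester, and mild acid closes the six-membered lactone on the β-CH2OH group; the tertiary hydroxyl is trans to the acetate arm and cannot lactonise.

Step 12
Reactants: 16 δ-lactone (C2=O); 17 2-bromopropene
Product: 19 dihydroxy enone (isopropenyl ketone at C2, primary C6–OH, tertiary C8–OH), via isopropenyllithium 18 (not isolated)
Conditions: 17, t-BuLi, Et2O, −78 °C; then 16, THF, −78 °C; NH4Cl (aq), −78 °C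
Reagents that add atoms: tert-butyllithium, [Li]C(C)(C)C (lithium of intermediate 18 only)
Why: Mono-addition of an alkenyllithium to a δ-lactone: the lithium hemiketalate is stable at −78 °C, so the ketone is released only on work-up. One extra equivalent is consumed by the tertiary hydroxyl; 19 equilibrates with its cyclic hemiketal.

Step 13
Reactants: 19 dihydroxy enone
Product: 20 (2S)-triol (C2 allylic alcohol, C6–OH, C8–OH)
Conditions: (R)-1-methyl-3,3-diphenyltetrahydro-1H,3H-pyrrolo[1,2-c][1,3,2]oxazaborole (cat.), catecholborane, PhMe, −78 °C
Reagents that add atoms: none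
Why: Corey–Bakshi–Shibata reduction, in which the α-branched alkenyl group acts as the large substituent, so the (R)-catalyst should give the (S)-carbinol at C2. The result is reagent-controlled because the nearest stereocentre is the quaternary C4 two bonds away; catecholborane avoids hydroboration of the alkene.

Step 14
Reactants: 20 (2S)-triol
Product: 23 δ-lactone with carbonyl at C6 and ring oxygen on C2 (2β-isopropenyl, trans-fused), via hydroxy aldehyde 21 (not isolated), via lactol 22 (not isolated)
Conditions: TEMPO (cat.), PhI(OAc)2, CH2Cl2, rt
Reagents that add atoms: none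
Why: Oxidative lactonisation of a 1,5-diol: the nitroxyl/iodine oxidant takes the primary alcohol first, the C2 hydroxyl captures the aldehyde, and the lactol is oxidised further. The medium is not basic, so C5, now α to the carbonyl, keeps its configuration.

Step 15
Reactants: 23 δ-lactone (C6=O)
Product: 22 lactol (anomeric mixture at C6)
Conditions: i-Bu2AlH, CH2Cl2, −78 °C
Reagents that add atoms: none
Why: Partial reduction of a δ-lactone stops at the aluminium hemiacetal at −78 °C; the free tertiary hydroxyl only consumes one equivalent of hydride.

Step 16
Reactants: 22 lactol; 24 tributyltin chloride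
Product: 27 hydroxy stannane (cyclopentane-fused 2β-isopropenyl-6α-(tributylstannyl)tetrahydropyran; 2,6-trans; C8 β-OH, C10 α-OTBS), via tributylstannyllithium 25 (not isolated), via anomeric chloride 26 (not isolated)
Conditions: 24, Li, THF, 0 °C; separately 22, Me2C=C(Cl)NMe2, CH2Cl2, 0 °C, then solvent change to THF; chloride added to the stannyllithium (3 equiv), −78 °C
Reagents that add atoms: 1-chloro-N,N,2-trimethylprop-1-en-1-amine, CC(C)=C(Cl)N(C)C (chlorine of intermediate 26 only); lithium, [Li] (in intermediate 25 only)
Why: Neutral conversion of a hemiacetal into the anomeric chloride, then displacement by a stannyl anion, is the known route to anomeric stannanes. The bulky nucleophile can reach C6 only along the equatorial α trajectory, because the β-axial approach is closed by the axial isopropenyl and methyl groups, so tin ends trans to the isopropenyl group. One equivalent of the stannyl anion is spent on the tertiary hydroxyl.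

Step 17
Reactants: 27 hydroxy stannane
Product: 28 hydroazulene diol (C6 α-OH, C8 β-OH, C10 α-OTBS, C1=C2 alkene, trans ring fusion)
Conditions: n-BuLi (2.3 equiv), THF, −78 → −40 °C; NH4Cl (aq), −78 °C
Reagents that add atoms: none
Why: Proposed new method: n-BuLi first deprotonates the C8 hydroxyl and then exchanges tin for lithium at C6 with retention, giving an equatorial (α) α-alkoxy organolithium whose rear lobe points along the β-axial direction, where C7 of the axial isopropenyl group lies; C6–C7 forms as O–C2 breaks through a five-membered envelope (C6, O, C2, C1, C7) held in an 8-oxabicyclo[3.2.1]octene-like array. The closest known reactions are the Wittig–Still [2,3] rearrangement of stannane-derived α-alkoxy organolithiums and the [2,3]-Wittig ring contractions of cyclic allyl ethers; here the allylic C–O bond is endocyclic and the alkene exocyclic, so the shift enlarges the ring, which has not been shown. The seven-membered carbocycle is closed by this sigmatropic C6–C7 bond formation while the six-membered ether opens, a one-carbon ring expansion with the oxygen leaving the ring. The new stereocentre C6 is fixed by retention in the exchange and inversion in the shift, that is by the α-tin/β-isopropenyl (2,6-trans) relationship of 27, and becomes the 6α-carbinol (S); the C1=C2 alkene can only be cis in the ring. The step needs the [2,3] shift to win over the radical [1,2] shift and over silyl migration: the trans-fused cyclopentane locks the chair that holds the isopropenyl group axial beside the reacting lobe, low temperature disfavours the [1,2] path, and the C8 oxygen is carried as a lithium alkoxide because a silyl ether there would sit 1,4 to the carbanion and invite retro-Brook migration, while the C10 silyl ether is out of reach. The cost is the syn-axial contact between the isopropenyl group and the C4 methyl, which is already present in 27 and is therefore not newly imposed in the transition state.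

Step 18
Reactants: 29 4-hydroxybenzoic acid
Product: 31 4-(tert-butyldimethylsilyloxy)benzoic acid, via silyl ester 30 (not isolated)
Conditions: TBSCl (2.3 equiv), imidazole, DMF, rt; then AcOH, THF–H2O, rt
Reagents that add atoms: tert-butyldimethylsilyl chloride, CC(C)(C)[Si](C)(C)Cl
Why: Exhaustive silylation followed by selective hydrolysis of the far more labile silyl ester is the usual way to an O-silylated hydroxybenzoic acid.

Step 19
Reactants: 28 hydroazulene diol; 31 4-(tert-butyldimethylsilyloxy)benzoic acid
Product: 33 C6 4-(tert-butyldimethylsilyloxy)benzoate of 28, via acid chloride 32 (not isolated)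
Conditions: 31, (COCl)2, DMF (cat.), CH2Cl2, 0 °C → rt; then 28, Et3N, DMAP, CH2Cl2, 0 °C → rt
Reagents that add atoms: oxalyl chloride, O=C(Cl)C(=O)Cl (chlorine of intermediate 32 only)
Why: DMAP-catalysed acylation with an acid chloride; the secondary C6 hydroxyl reacts, while the tertiary C8 hydroxyl, flanked by the isopropyl group, does not. C6 keeps its configuration because the C–O bond is not touched.

Step 20
Reactants: 33 bis-silyl ester
Product: 34 (1S,3R,3aS,4S,8aR)-1,3-dihydroxy-3-isopropyl-6,8a-dimethyl-1,2,3,3a,4,5,8,8a-octahydroazulen-4-yl 4-hydroxybenzoate
Conditions: Bu4NF, AcOH, THF, 0 °C → rt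
Reagents that add atoms: none
Why: Fluoride cleaves the aryl and the secondary alkyl silyl ether; buffering with acetic acid keeps the liberated phenoxide and alkoxides from attacking or shifting the ester.

## Compound list

1 | 2-methylcyclopentane-1,3-dione | CC1C(=O)CCC1=O | starting material
2 | allyl bromide | C=CCBr | starting material
3 | 2-allyl-2-methylcyclopentane-1,3-dione | C=CCC1(C)C(=O)CCC1=O | intermediate
4 | (2S,3S)-2-allyl-3-hydroxy-2-methylcyclopentan-1-one | C=CC[C@@]1(C)[C@@H](O)CCC1=O | intermediate
5 | (2S,3S)-2-allyl-3-(tert-butyldimethylsilyloxy)-2-methylcyclopentan-1-one | C=CC[C@@]1(C)[C@@H](O[Si](C)(C)C(C)(C)C)CCC1=O | intermediate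
6 | aldol adduct, 5-(2-hydroxypropan-2-yl) derivative of 5 (C8 epimers) | C=CC[C@@]1(C)[C@@H](O[Si](C)(C)C(C)(C)C)CC(C(C)(C)O)C1=O | intermediate
7 | tertiary mesylate of 6 | C=CC[C@@]1(C)[C@@H](O[Si](C)(C)C(C)(C)C)CC(C(C)(C)OS(C)(=O)=O)C1=O | intermediate
8 | (2S,3S)-2-allyl-3-(tert-butyldimethylsilyloxy)-2-methyl-5-(propan-2-ylidene)cyclopentan-1-one | C=CC[C@@]1(C)[C@@H](O[Si](C)(C)C(C)(C)C)CC(=C(C)C)C1=O | intermediate
9 | lithium enolate (C5–OLi, C5=C8, isopropyl on C8) | C=CC[C@@]1(C)[C@@H](O[Si](C)(C)C(C)(C)C)CC(C(C)C)=C1O[Li] | intermediate
10 | enol triflate (C5–OTf, C5=C8, isopropyl on C8) | C=CC[C@@]1(C)[C@@H](O[Si](C)(C)C(C)(C)C)CC(C(C)C)=C1OS(=O)(=O)C(F)(F)F | intermediate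
11 | cyclopentene (C5H=C8 with isopropyl; C4 β-methyl/α-allyl; C10 α-OTBS) | C=CC[C@@]1(C)[C@@H](O[Si](C)(C)C(C)(C)C)CC(C(C)C)=C1 | intermediate
12 | homoallylic alcohol (C5 β-CH2OH; C8=C9) | C=CC[C@@]1(C)[C@@H](O[Si](C)(C)C(C)(C)C)C=C(C(C)C)[C@@H]1CO | intermediate
13 | C8–C9 β-epoxide of 12 | C=CC[C@@]1(C)[C@@H](O[Si](C)(C)C(C)(C)C)[C@@H]2O[C@]2(C(C)C)[C@@H]1CO | intermediate
14 | diol (C5 β-CH2OH; C8 β-OH, α-isopropyl) | C=CC[C@@]1(C)[C@@H](O[Si](C)(C)C(C)(C)C)C[C@@](O)(C(C)C)[C@@H]1CO | intermediate
15 | hydroxy methyl ester (C2 as CO2Me) | COC(=O)C[C@@]1(C)[C@@H](O[Si](C)(C)C(C)(C)C)C[C@@](O)(C(C)C)[C@@H]1CO | intermediate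
16 | trans-fused δ-lactone, carbonyl at C2, ring oxygen on C6 | O=C1C[C@@]2(C)[C@@H](O[Si](C)(C)C(C)(C)C)C[C@@](O)(C(C)C)[C@@H]2CO1 | intermediate
17 | 2-bromopropene | C=C(C)Br | starting material
18 | isopropenyllithium | [Li]C(C)=C | intermediate
19 | dihydroxy enone (isopropenyl ketone at C2) | C=C(C)C(=O)C[C@@]1(C)[C@@H](O[Si](C)(C)C(C)(C)C)C[C@@](O)(C(C)C)[C@@H]1CO | intermediate
20 | (2S)-triol | C=C(C)[C@@H](O)C[C@@]1(C)[C@@H](O[Si](C)(C)C(C)(C)C)C[C@@](O)(C(C)C)[C@@H]1CO | intermediate
21 | hydroxy aldehyde (C6 aldehyde, C2 alcohol) | C=C(C)[C@@H](O)C[C@@]1(C)[C@@H](O[Si](C)(C)C(C)(C)C)C[C@@](O)(C(C)C)[C@@H]1C=O | intermediate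
22 | lactol (C6 hemiacetal, anomeric mixture; 2β-isopropenyl) | C=C(C)[C@@H]1C[C@]2(C)[C@@H](C(O)O1)[C@](O)(C(C)C)C[C@@H]2O[Si](C)(C)C(C)(C)C | intermediate
23 | trans-fused δ-lactone, carbonyl at C6, ring oxygen on C2 (2β-isopropenyl) | C=C(C)[C@@H]1C[C@]2(C)[C@@H](C(=O)O1)[C@](O)(C(C)C)C[C@@H]2O[Si](C)(C)C(C)(C)C | intermediate
24 | tributyltin chloride | CCCC[Sn](Cl)(CCCC)CCCC | starting material
25 | tributylstannyllithium | [Li][Sn](CCCC)(CCCC)CCCC | intermediate
26 | anomeric chloride (C6, configuration not assigned) | C=C(C)[C@@H]1C[C@]2(C)[C@@H](C(Cl)O1)[C@](O)(C(C)C)C[C@@H]2O[Si](C)(C)C(C)(C)C | intermediate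
27 | hydroxy stannane (2β-isopropenyl, 6α-tributylstannyl, 2,6-trans) | C=C(C)[C@@H]1C[C@]2(C)[C@@H]([C@H](O1)[Sn](CCCC)(CCCC)CCCC)[C@](O)(C(C)C)C[C@@H]2O[Si](C)(C)C(C)(C)C | intermediate
28 | hydroazulene diol (C6 α-OH, C8 β-OH, C10 α-OTBS) | CC1=CC[C@]2(C)[C@@H]([C@@H](O)C1)[C@](O)(C(C)C)C[C@@H]2O[Si](C)(C)C(C)(C)C | intermediate
29 | 4-hydroxybenzoic acid | O=C(O)c1ccc(O)cc1 | starting material
30 | tert-butyldimethylsilyl 4-(tert-butyldimethylsilyloxy)benzoate | CC(C)(C)[Si](C)(C)OC(=O)c1ccc(O[Si](C)(C)C(C)(C)C)cc1 | intermediate
31 | 4-(tert-butyldimethylsilyloxy)benzoic acid | O=C(O)c1ccc(O[Si](C)(C)C(C)(C)C)cc1 | intermediate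
32 | 4-(tert-butyldimethylsilyloxy)benzoyl chloride | O=C(Cl)c1ccc(O[Si](C)(C)C(C)(C)C)cc1 | intermediate
33 | C6 4-(tert-butyldimethylsilyloxy)benzoate of 28 | CC1=CC[C@]2(C)[C@@H]([C@@H](OC(=O)c3ccc(O[Si](C)(C)C(C)(C)C)cc3)C1)[C@](O)(C(C)C)C[C@@H]2O[Si](C)(C)C(C)(C)C | intermediate
34 | (1S,3R,3aS,4S,8aR)-1,3-dihydroxy-3-isopropyl-6,8a-dimethyl-1,2,3,3a,4,5,8,8a-octahydroazulen-4-yl 4-hydroxybenzoate | CC1=CC[C@]2(C)[C@@H]([C@@H](OC(=O)c3ccc(O)cc3)C1)[C@](O)(C(C)C)C[C@@H]2O | target

## Step count and least certain steps

Total: 20 steps. Longest linear sequence: 19 steps (steps 1–17, 19 and 20); step 18 is a one-step side branch.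

**Step 17 (key step, proposed new method).** The bridged transition state may not be reached. The pyran can twist away from the chair to relieve the syn-axial isopropenyl/methyl contact, which moves the alkene terminus away from C6; the organolithium then undergoes the radical [1,2] shift (ring contraction) or simply survives to be protonated on work-up. Fallback by known chemistry, from diol 14 to diol 28: the primary alcohol of 14 is oxidised with TEMPO/PhI(OAc)2 to the β-hydroxy aldehyde F1. Brown methallylation with (−)-B-methallyldiisopinocampheylborane (from (+)-α-pinene) gives the diene diol F2, with the (S)-carbinol at C6 under reagent control. Ring-closing metathesis between the allyl and methallyl groups with the second-generation Grubbs catalyst RuCl2(=CHPh)(PCy3)(H2IMes) closes the seven-membered ring at C1=C2 and returns to 28.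

**Step 16.** Elimination of HCl from the anomeric chloride toward the enol ether, reduction by the stannyl anion, or reaction of the chloroenamine with the C2 hydroxyl of the ring-opened lactol can each consume material. If displacement takes an ionic course with axial attack, tin would end cis to the isopropenyl group. Fallback, from lactol 22 to diol 28 without the stannane: 22 is converted with PhSSPh/Bu3P into the S-phenyl thioacetal F3. After deprotonation of the hydroxyl with n-BuLi, reductive lithiation with lithium 4,4'-di-tert-butylbiphenylide at −78 °C and warming to −40 °C lets the 6-lithio species settle in the uncrowded equatorial position, from which the same [2,3] shift leads to 28.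

**Step 8.** Facial selectivity may be poor, since the two faces at C5 differ only by methyl versus allyl on C4 and by the more distant silyl ether. Hydrogen may also be transferred from the isopropyl methine instead of C9. Fallback, from triflate 10 to diol 14 (it also bypasses steps 9 and 10):
- Stille coupling of 10 with Bu3SnCH2OH (Pd(PPh3)4, LiCl) gives the tetrasubstituted allylic alcohol F4.
- VO(acac)2/t-BuOOH gives the β-epoxy alcohol F5.
- Dess–Martin oxidation gives the epoxy aldehyde F6.
- SmI2 in THF/MeOH at −78 °C cleaves the C5–O bond, and brief equilibration with Et3N places the formyl group trans to the isopropyl group, giving the β-hydroxy aldehyde F1 described above.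
- NaBH4 returns to 14. Here C5 is set by thermodynamic control.

**Step 13.** Catalyst control may be eroded: the small substituent is a neopentyl-type methylene, the two free hydroxyls consume borane and can deliver hydride without the catalyst, and the cyclic hemiketal hides the ketone. Fallback, from lactone 16 to triol 20: i-Bu2AlH reduces 16 to the C2 lactol F7. Its open hydroxy aldehyde form is coupled with 2-bromopropene 17 in a catalytic asymmetric Nozaki–Hiyama–Kishi reaction (CrCl2, NiCl2, chiral sulfonamide–oxazoline ligand), so that C2 is set in the C–C bond formation.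

## Further compounds

F1 | step 17 | β-hydroxy aldehyde (C6 aldehyde on C5, β; C8 β-OH; allyl retained) | C=CC[C@@]1(C)[C@@H](O[Si](C)(C)C(C)(C)C)C[C@@](O)(C(C)C)[C@@H]1C=O
F2 | step 17 | diene diol (C6 (S)-carbinol bearing methallyl; allyl on C4) | C=CC[C@@]1(C)[C@@H](O[Si](C)(C)C(C)(C)C)C[C@@](O)(C(C)C)[C@@H]1[C@@H](O)CC(C)=C
F3 | step 16 | S-phenyl thioacetal at C6 (anomeric configuration not assigned) | C=C(C)[C@@H]1C[C@]2(C)[C@@H](C(Sc3ccccc3)O1)[C@](O)(C(C)C)C[C@@H]2O[Si](C)(C)C(C)(C)C
F4 | step 8 | tetrasubstituted allylic alcohol (C5–CH2OH, C5=C8) | C=CC[C@@]1(C)[C@@H](O[Si](C)(C)C(C)(C)C)CC(C(C)C)=C1CO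
F5 | step 8 | C5–C8 β-epoxy alcohol | C=CC[C@@]1(C)[C@@H](O[Si](C)(C)C(C)(C)C)C[C@]2(C(C)C)O[C@]12CO
F6 | step 8 | C5–C8 β-epoxy aldehyde | C=CC[C@@]1(C)[C@@H](O[Si](C)(C)C(C)(C)C)C[C@]2(C(C)C)O[C@]12C=O
F7 | step 13 | C2 lactol of 16 (anomeric mixture) | OC1C[C@@]2(C)[C@@H](O[Si](C)(C)C(C)(C)C)C[C@@](O)(C(C)C)[C@@H]2CO1
A1 | alternative 1 | 3,6-dimethylcyclohepta-2,5-dien-1-one | CC1=CCC(C)=CC(=O)C1
A2 | alternative 1 | dimethyl[1-(trimethylsilyl)ethenyl]aluminium | C[Al](C)C(=C)[Si](C)(C)C
A3 | alternative 1 | isobutyraldehyde | CC(C)C=O
A4 | alternative 1 | trans-4-(1-silylvinyl)-5-(1-hydroxy-2-methylpropyl)cycloheptenone | CC1=CC[C@@](C)(C(=C)[Si](C)(C)C)[C@@H](C(=O)C1)[C@@H](C(C)C)O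
A5 | alternative 2 | methyl 2-diazobut-3-enoate | COC(=O)C(=[N+]=[N-])C=C
A6 | alternative 2 | 2-(1-ethoxyvinyl)-3-methylcyclopent-2-en-1-one | CCOC(=C)C1=C(C)CCC1=O
A7 | alternative 2 | bicyclic ethoxy dienoate with quaternary C4 | COC(=O)C1=CC[C@@]2(C)CCC(=O)C2=C(OCC)C1
A8 | alternative 3 | thymoquinone | CC1=CC(=O)C(C(C)C)=CC1=O
A9 | alternative 3 | isoprene | C=CC(C)=C
A10 | alternative 3 | cis-decalin hydroxy mesylate (C4–C6 ring fusion, C6 hydroxyl, C5 mesylate) | CC1=CC[C@@]2(C)[C@@H](O[Si](C)(C)C(C)(C)C)C[C@@](O[Si](CC)(CC)CC)(C(C)C)[C@H](OS(C)(=O)=O)[C@@]2(O)C1
A11 | alternative 3 | trans-fused C6-keto hydroazulene bis-silyl ether | CC1=CC[C@]2(C)[C@@H](C(=O)C1)[C@](O[Si](CC)(CC)CC)(C(C)C)C[C@@H]2O[Si](C)(C)C(C)(C)C
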